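A direct plan would make rings A, B and C separately and join them through the two methylene bridges. The benzylated, brominated ring C ketone A1 would be coupled under nickel catalysis with the hydrazone of the tribenzylated formyl-phloroacetophenone A2. Debenzylation would give the two-ring polyphenol A3, and ring A would be added last as the ortho-quinone methide of aspidinol. Its weakest steps would be:
(a) the O-alkylation sequence leading to A1, which must place two benzyl groups and one methyl group on one butyrophenone; both ortho hydroxyls are chelated and hardly differ, yet this step alone would fix the ring C pattern;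
(b) the nickel-catalysed coupling of the aryl bromide A1 with the hydrazone of A2, which would have to form a diarylmethane with four ortho substituents beside two enolisable ketones, and for which five benzyl groups would be carried;
(c) the final intermolecular quinone methide alkylation of unprotected A3, where bridge exchange and oligomerisation would cost the most advanced material.

**Plan of the new route**
- Ring C (numbered from the bridge carbon C1: C2 OH, C3 butanoyl, C4 OMe, C5 Me, C6 OH) is grown on ring B, not coupled to it. The retrosynthesis cuts C2–C3 and C4–C5 of ring C and the C1–CH2 bond (as a Knoevenagel C=C).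
- Feature used: C1 lies between two hydroxylated carbons and ring B has a hydroxyl ortho to the bridge, so O(ring B)–C2(=O)–C1–CH2 is a latent 3-acyl-dihydrocoumarin. C6–C5–CH3 is a propanoyl group, and C4(OMe)–C3(COPr) is an acylketene dimethyl acetal.
- Ring order: A and B are joined first, on two monomers. The ring B aldehyde is condensed with methyl 3-oxopentanoate to a 3-propanoylcoumarin, the ketene acetal adds C4 and C3, and ring C is closed last.
- The weak steps vanish: the ring C methoxy group arrives on a ketene acetal carbon, so no hydroxyls need telling apart and no benzyl group is used. The bridge carbon is a formyl carbon condensed with a CH-acid, so no hindered cross-coupling is needed. The last step is an intramolecular ring closure that releases a phenol.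

Key step: step 8

Remark: the target has no stereocentre; the centres and double-bond geometries of 12, 16 and 17 are transient.
Remark: the Knoevenagel adduct could lactonise onto either hydroxyl beside the formyl group; 13 is drawn closed onto the hydroxyl para to the acetyl group, and the other isomer would give the same 18.

**Route**

Step 1
Reactants: 1 2-methylphloroglucinol (2-methylbenzene-1,3,5-triol); 2 butanoyl chloride
Product: 3 1-(2,4,6-trihydroxy-3-methylphenyl)butan-1-one
Conditions: AlCl3 (3 equiv), PhNO2/CH2Cl2, 0 to 45 °C; aq. HCl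
Reagents that add atoms: none
Why: Friedel–Crafts C-acylation at one of the two equivalent free positions of the triol should stop after one acyl group, because the aryl ketone is deactivated.

Step 2
Reactants: 3 1-(2,4,6-trihydroxy-3-methylphenyl)butan-1-one
Product: 4 aspidinol, 1-(2,6-dihydroxy-4-methoxy-3-methylphenyl)butan-1-one
Conditions: Me2SO4 (1.0 equiv), K2CO3 (1.1 equiv), acetone, rt to 40 °C
Reagents that add atoms: dimethyl sulfate, COS(=O)(=O)OC
Why: Williamson O-methylation should take the hydroxyl para to the ketone, the most acidic one and the only one not tied to the carbonyl oxygen by a hydrogen bond.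

Step 3
Reactants: 5 phloroacetophenone, 1-(2,4,6-trihydroxyphenyl)ethan-1-one
Product: 7 3-acetyl-2,4,6-trihydroxybenzaldehyde, via iminium chloride 6 (not isolated)
Conditions: POCl3 (1.2 equiv), DMF (1.5 equiv), EtOAc, 0 °C to rt; then H2O, 60 °C
Reagents that add atoms: N,N-dimethylformamide, CN(C)C=O; water, O
Why: Vilsmeier–Haack formylation at one of two equivalent free positions should stop at the mono-aldehyde, since the first formyl group deactivates the ring; its carbon is the future B–C bridge.

Step 4
Reactants: 4 aspidinol; 7 3-acetyl-2,4,6-trihydroxybenzaldehyde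
Product: 10 3-acetyl-5-[(3-butanoyl-2,4-dihydroxy-6-methoxy-5-methylphenyl)methyl]-2,4,6-trihydroxybenzaldehyde, via Mannich base 8 (not isolated), via ortho-quinone methide 9 (not isolated)
Conditions: [CH2=NMe2]I (1.0 equiv), Et3N (1.0 equiv), MeCN, rt, 2 h; then 7 (1.2 equiv), 80 °C
Reagents that add atoms: N,N-dimethylmethyleneiminium iodide, C=[N+](C)C.[I-]
Why: Mannich aminomethylation of the only free position of 4, thermal loss of dimethylamine to 9 and Michael addition of the single free ring carbon of 7 should give the A–B diarylmethane without double alkylation, on two simple monomers instead of on late material.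

Step 5
Reactants: 10 the A–B aldehyde; 11 methyl 3-oxopentanoate
Product: 13 6-acetyl-8-[(3-butanoyl-2,4-dihydroxy-6-methoxy-5-methylphenyl)methyl]-5,7-dihydroxy-3-propanoyl-2H-chromen-2-one, via alkylidene keto ester 12 (not isolated)
Conditions: 11 (1.5 equiv), piperidine (0.2 equiv), AcOH (0.2 equiv), EtOH, 70 °C
Reagents that add atoms: none
Why: Knoevenagel condensation of the salicylaldehyde with the β-keto ester, then lactonisation of the Z adduct onto a flanking phenol (the classical 3-acylcoumarin synthesis), should join the formyl carbon to the future C1 of ring C and tie C2 to ring B as a lactone, with no aromatic substitution and hence no bridge exchange.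

Step 6
Reactants: 2 butanoyl chloride; 14 1,1-dimethoxyethene
Product: 15 1,1-dimethoxyhex-1-en-3-one
Conditions: 14 (2.2 equiv), Et2O, 0 °C to rt; distil
Reagents that add atoms: none
Why: C-acylation of the nucleophilic ketene acetal by the acid chloride (enol ether acylation) should give the push–pull acylketene acetal, the second equivalent of 14 taking up the hydrogen chloride.

Step 7
Reactants: 13 the 3-propanoylcoumarin; 15 1,1-dimethoxyhex-1-en-3-one
Product: 16 6-acetyl-8-[(3-butanoyl-2,4-dihydroxy-6-methoxy-5-methylphenyl)methyl]-5,7-dihydroxy-3-[(3E)-3-methoxy-2-methyl-5-oxooct-3-enoyl]-2H-chromen-2-one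
Conditions: NaH (5.3 equiv), DMF, 0 °C; then 15 (1.5 equiv), 0 °C to rt; AcOH, 0 °C
Reagents that add atoms: none
Why: Nucleophilic vinylic substitution (addition–elimination of a ketone enolate on an α-oxo ketene acetal): once the four phenols are phenoxides the two aryl ketones are vinylogous carboxylates, so the propanoyl CH2 should be the only carbon acid left; its enolate adds to the acetal carbon of 15 and expels methoxide, which forms C4–C5 of ring C and creates a side-chain centre as a racemate of no consequence.

Step 8
Reactants: 16 the chain-extended coumarin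
Product: 18 CNP0184345.0, 1-[3-[[3-acetyl-5-[(3-butanoyl-2,6-dihydroxy-4-methoxy-5-methylphenyl)methyl]-2,4,6-trihydroxyphenyl]methyl]-2,6-dihydroxy-4-methoxy-5-methylphenyl]butan-1-one, via dihydrocoumarin 17 (not isolated)
Conditions: H2 (1 atm), 5% Pd/C, EtOAc/THF, rt; filter; then DBU (4 equiv), MeCN, 0 °C to rt; aq. citric acid
Reagents that add atoms: none
Why: Hydrogenation should saturate the electron-poor C3=C4 bond of the 3-acylcoumarin, which turns the former formyl carbon into the methylene bridge and the conjugated lactone into a plain aryl ester (17). DBU then removes the proton at C2 of the side chain; the extended enolate attacks the lactone carbonyl through its C4 terminus in a 6-exo-trig Dieckmann (Claisen) closure of C2–C3 of ring C, the ring B phenoxide leaves, and the triketone tautomerises to the arene. The closest known reaction types are the biomimetic Claisen cyclisation of 3,5,7-triketo esters to acylphloroglucinols and the Baker–Venkataraman acyl transfer from an aryl ester to an enolate. No stereocentre is created, and the labile centres of 17 vanish on aromatisation. The step needs Claisen rather than aldol closure and the methoxy group on C4: attack of the lactone α-carbon on the butanoyl carbonyl would give a quaternary carbon that cannot aromatise and should revert, while the methoxy group is fixed as the enol ether brought in by 15 and the methyl, hydroxyl and butanoyl positions follow from the chain order. The lactone oxygen returns as the ring B hydroxyl, so either lactone isomer of 13 would converge on 18.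

**Compound list**
1 | 2-methylphloroglucinol (2-methylbenzene-1,3,5-triol) | Cc1c(O)cc(O)cc1O | starting material
2 | butanoyl chloride | CCCC(=O)Cl | starting material
3 | 1-(2,4,6-trihydroxy-3-methylphenyl)butan-1-one | CCCC(=O)c1c(O)cc(O)c(C)c1O | intermediate
4 | aspidinol, 1-(2,6-dihydroxy-4-methoxy-3-methylphenyl)butan-1-one | CCCC(=O)c1c(O)cc(OC)c(C)c1O | intermediate
5 | phloroacetophenone, 1-(2,4,6-trihydroxyphenyl)ethan-1-one | CC(=O)c1c(O)cc(O)cc1O | starting material
6 | N-[(3-acetyl-2,4,6-trihydroxyphenyl)methylidene]-N-methylmethanaminium chloride | CC(=O)c1c(O)cc(O)c(C=[N+](C)C)c1O.[Cl-] | intermediate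
7 | 3-acetyl-2,4,6-trihydroxybenzaldehyde | CC(=O)c1c(O)cc(O)c(C=O)c1O | intermediate
8 | 1-[3-[(dimethylamino)methyl]-2,6-dihydroxy-4-methoxy-5-methylphenyl]butan-1-one | CCCC(=O)c1c(O)c(CN(C)C)c(OC)c(C)c1O | intermediate
9 | 2-butanoyl-3-hydroxy-5-methoxy-4-methyl-6-methylidenecyclohexa-2,4-dien-1-one | CCCC(=O)C1=C(O)C(C)=C(OC)C(=C)C1=O | intermediate
10 | 3-acetyl-5-[(3-butanoyl-2,4-dihydroxy-6-methoxy-5-methylphenyl)methyl]-2,4,6-trihydroxybenzaldehyde | CCCC(=O)c1c(O)c(C)c(OC)c(Cc2c(O)c(C=O)c(O)c(C(C)=O)c2O)c1O | intermediate
11 | methyl 3-oxopentanoate | CCC(=O)CC(=O)OC | starting material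
12 | methyl (2Z)-2-[[3-acetyl-5-[(3-butanoyl-2,4-dihydroxy-6-methoxy-5-methylphenyl)methyl]-2,4,6-trihydroxyphenyl]methylidene]-3-oxopentanoate | COC(=O)/C(C(=O)CC)=C\c1c(O)c(C(C)=O)c(O)c(Cc2c(O)c(C(=O)CCC)c(O)c(C)c2OC)c1O | intermediate
13 | 6-acetyl-8-[(3-butanoyl-2,4-dihydroxy-6-methoxy-5-methylphenyl)methyl]-5,7-dihydroxy-3-propanoyl-2H-chromen-2-one | CCC(=O)C1=Cc2c(O)c(C(C)=O)c(O)c(Cc3c(O)c(C(=O)CCC)c(O)c(C)c3OC)c2OC1=O | intermediate
14 | 1,1-dimethoxyethene | C=C(OC)OC | starting material
15 | 1,1-dimethoxyhex-1-en-3-one | CCCC(=O)C=C(OC)OC | intermediate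
16 | 6-acetyl-8-[(3-butanoyl-2,4-dihydroxy-6-methoxy-5-methylphenyl)methyl]-5,7-dihydroxy-3-[(3E)-3-methoxy-2-methyl-5-oxooct-3-enoyl]-2H-chromen-2-one (racemic at C2 of the side chain) | CCCC(=O)/C=C(OC)\C(C)C(=O)C1=Cc2c(O)c(C(C)=O)c(O)c(Cc3c(O)c(C(=O)CCC)c(O)c(C)c3OC)c2OC1=O | intermediate
17 | 6-acetyl-8-[(3-butanoyl-2,4-dihydroxy-6-methoxy-5-methylphenyl)methyl]-5,7-dihydroxy-3-[(3E)-3-methoxy-2-methyl-5-oxooct-3-enoyl]-3,4-dihydro-2H-chromen-2-one (mixture of diastereomers) | CCCC(=O)/C=C(OC)\C(C)C(=O)C1Cc2c(O)c(C(C)=O)c(O)c(Cc3c(O)c(C(=O)CCC)c(O)c(C)c3OC)c2OC1=O | intermediate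
18 | CNP0184345.0, 1-[3-[[3-acetyl-5-[(3-butanoyl-2,6-dihydroxy-4-methoxy-5-methylphenyl)methyl]-2,4,6-trihydroxyphenyl]methyl]-2,6-dihydroxy-4-methoxy-5-methylphenyl]butan-1-one | CCCC(=O)c1c(O)c(C)c(OC)c(Cc2c(O)c(Cc3c(O)c(C)c(OC)c(C(=O)CCC)c3O)c(O)c(C(C)=O)c2O)c1O | target

**Step count and risks**
Total: 8 steps. Longest linear sequence: 6 steps (1, 2, 4, 5, 7, 8).

Steps most likely to fail:

1. Step 8. The base may deprotonate the lactone α-carbon instead of the side chain, so that the enolate shuts down the lactone as acyl donor and the closure stalls; the hydrogenation may also touch the vinylogous ester. Fallback: set out from 16, hydrogenate and isolate 17, then heat it in toluene at 110 °C without base. The β-keto aryl ester should lose the ring B phenol within the molecule to give the acylketene (5E)-2-[[3-acetyl-5-[(3-butanoyl-2,4-dihydroxy-6-methoxy-5-methylphenyl)methyl]-2,4,6-trihydroxyphenyl]methyl]-5-methoxy-4-methyldeca-1,5-diene-1,3,7-trione F1. Its dienol form should close by 6π-electrocyclisation and tautomerise, which comes back to the route at 18.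

2. Step 7. Enolisation at an aryl ketone, O-vinylation of phenoxides by 15 or conjugate addition to the coumarin may compete. Fallback: set out from 13 and change from the anionic to a Lewis-acid Mukaiyama–Michael manifold. Silylation (Me3SiCl, Et3N; then TMSOTf, Et3N, CH2Cl2) should give 6-acetyl-8-[[3-butanoyl-6-methoxy-5-methyl-2,4-bis(trimethylsilyloxy)phenyl]methyl]-5,7-bis(trimethylsilyloxy)-3-[(1Z)-1-(trimethylsilyloxy)prop-1-enyl]-2H-chromen-2-one F2, with the coumarinyl ketone expected to enolise first. F2 would add to 15 under TMSOTf at −78 °C with loss of methanol, and mild aqueous work-up would cleave the silyl ethers and come back at 16.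

3. Step 4. The doubly acylated phloroglucinol 7 may be too weak a nucleophile, so that the quinone methide oligomerises or stays as its amine adduct. Fallback: set out from 4 and 5 and change the order of bond formation. The quinone methide 9 (from 4 via 8) would be trapped by phloroacetophenone 5 (3 equiv, to suppress double alkylation) to give 1-[3-[(3-acetyl-2,4,6-trihydroxyphenyl)methyl]-2,6-dihydroxy-4-methoxy-5-methylphenyl]butan-1-one F3. Vilsmeier–Haack formylation (POCl3, DMF, EtOAc; then H2O) at the single free ring carbon of F3 would proceed through N-[[3-acetyl-5-[(3-butanoyl-2,4-dihydroxy-6-methoxy-5-methylphenyl)methyl]-2,4,6-trihydroxyphenyl]methylidene]-N-methylmethanaminium chloride F4 and come back at 10.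

Further compounds
F1 | step 8 | (5E)-2-[[3-acetyl-5-[(3-butanoyl-2,4-dihydroxy-6-methoxy-5-methylphenyl)methyl]-2,4,6-trihydroxyphenyl]methyl]-5-methoxy-4-methyldeca-1,5-diene-1,3,7-trione | CCCC(=O)/C=C(OC)\C(C)C(=O)C(=C=O)Cc1c(O)c(C(C)=O)c(O)c(Cc2c(O)c(C(=O)CCC)c(O)c(C)c2OC)c1O
F2 | step 7 | 6-acetyl-8-[[3-butanoyl-6-methoxy-5-methyl-2,4-bis(trimethylsilyloxy)phenyl]methyl]-5,7-bis(trimethylsilyloxy)-3-[(1Z)-1-(trimethylsilyloxy)prop-1-enyl]-2H-chromen-2-one | C/C=C(\O[Si](C)(C)C)C1=Cc2c(O[Si](C)(C)C)c(C(C)=O)c(O[Si](C)(C)C)c(Cc3c(O[Si](C)(C)C)c(C(=O)CCC)c(O[Si](C)(C)C)c(C)c3OC)c2OC1=O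
F3 | step 4 | 1-[3-[(3-acetyl-2,4,6-trihydroxyphenyl)methyl]-2,6-dihydroxy-4-methoxy-5-methylphenyl]butan-1-one | CCCC(=O)c1c(O)c(C)c(OC)c(Cc2c(O)cc(O)c(C(C)=O)c2O)c1O
F4 | step 4 | N-[[3-acetyl-5-[(3-butanoyl-2,4-dihydroxy-6-methoxy-5-methylphenyl)methyl]-2,4,6-trihydroxyphenyl]methylidene]-N-methylmethanaminium chloride | CCCC(=O)c1c(O)c(C)c(OC)c(Cc2c(O)c(C=[N+](C)C)c(O)c(C(C)=O)c2O)c1O.[Cl-]
A1 | direct plan | 1-[2,4-bis(benzyloxy)-3-bromo-6-methoxy-5-methylphenyl]butan-1-one | CCCC(=O)c1c(OC)c(C)c(OCc2ccccc2)c(Br)c1OCc1ccccc1
A2 | direct plan | 3-acetyl-2,4,6-tris(benzyloxy)benzaldehyde | CC(=O)c1c(OCc2ccccc2)cc(OCc2ccccc2)c(C=O)c1OCc1ccccc1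
A3 | direct plan | 1-[3-[(3-acetyl-2,4,6-trihydroxyphenyl)methyl]-2,4-dihydroxy-6-methoxy-5-methylphenyl]butan-1-one | CC(=O)c1c(O)cc(O)c(Cc2c(O)c(C)c(OC)c(C(=O)CCC)c2O)c1O
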